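It is tempting to read the excess of Z over J against the clock, but the dawn and noon runs, which differ in Q, then disagree, so I read it against conversion, the part of J and Z together that has reacted.

| setting | dawn | noon | flask |
|---|---|---|---|
| J | 0.050 M | 0.050 M | 0.050 M |
| Z | 0.050 M | 0.050 M | 0.050 M |
| Q | 2 equiv (fed, over 8.0 s) | 1.3 equiv (fed, over 8.0 s) | 2.00 equiv (fed, over 8.0 s) |
| X | 3.9 mol% | 3.9 mol% | 3.9 mol% |
| remark | the very flask that is asked about, followed so far | run made earlier |  |
| time |  |  | 10 min |

- L is single-handed; J and Z are mirror images of each other, charged as a racemate, each of them at the stated concentration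
- the analysis behind the earlier runs scatters by 1.5 percentage points, standard deviation

- whether the excess of Z over J among what is left of the two reaches 99% by 10 min (yes / no)
- the highest excess of Z over J among what is left of the two up to 10 min

| run | time / min | Z / % | J / % |
|---|---|---|---|
| dawn | 0.250 | 50 | 51 |
| dawn | 0.833 | 47 | 48 |
| dawn | 1.33 | 47 | 43 |
| dawn | 2.00 | 46 | 39 |
| dawn | 3.00 | 40 | 33 |
| dawn | 4.00 | 37 | 25 |
| dawn | 5.00 | 35 | 26 |
| noon | 0.417 | 51 | 49 |
| noon | 1.00 | 49 | 49 |
| noon | 2.00 | 47 | 41 |
| noon | 3.00 | 42 | 37 |
| noon | 4.00 | 40 | 33 |
| noon | 6.00 | 34 | 27 |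
| noon | 8.00 | 33 | 24 |

(scatter of a reading: 1.5 percentage points)

I compare the last reading of each run. In the dawn run, which is this flask so far, 61.0% of J and Z is left at 5.00 min, with an excess of 14.8%. In the noon run, 57.0% is left at 8.00 min, with an excess of 15.8%. Dividing excess by conversion gives 0.378 at dawn and 0.367 at noon, alike as readings with a scatter of 1.5 percentage points, although Q differs. I call this ratio the excess gain: excess won per unit of conversion.

So I need the conversion at 10 min. This flask holds 2.00 equiv of Q on J, as much as J and Z together. If each molecule takes one Q, Q falls in step with them, and I take the rate as second order in what is left, not pseudo-first-order. That leaves 43.9% at 10 min, so my estimate of the excess there, which I also take as its highest value, is 21.2%, and I answer no to reaching the wanted level.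

The forecast, “Extrapolating with slowing rates”, gives no and 27%.

The flask gives no and 17.5%.

    Q + L + J → L + D (k = 77.0 M⁻² s⁻¹)
    Q + L + Z → L + G (k = 26.0 M⁻² s⁻¹)
    X ⇌ L (K = 1.30, k = 0.00430 s⁻¹)
    Q + L → E (k = 0.0530 M⁻¹ s⁻¹)
    J ⇌ Z (k = 0.00190 s⁻¹)

In this flask the excess is 16.4% at 5.00 min and 16.0% at 10.0 min, while J and Z interconvert with a relaxation half-life, by that step alone and both ways together, of 3.04 min. With D and G together at 58.5%, the gain gives 22.1%, above the excess there.

In the neighbour charged with 0.500 equiv of Q, Q is the limiting reagent, and at one Q per molecule its charge covers 25.0% of J and Z together, so the gain gives 9.45%. The computed top there is 4.95%, lower again.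

The numbers in the tables come from a simulation for substances that don't exist; the scatter is artificial.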